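**Plan**

Ring A is numbered C1 (CO2H), C2 (OMe), C3 (side chain), C6 (aryloxy); ring B is C1′ (ether O), C2′ (OH), C4′ (Me), C6′ (enone arm).
Retrosynthetic cuts: first the C6′–alkene bond of ring B (Heck), then the C6–O ether bond and the C1–CO2H bond of ring A together, last the benzylic C–C bond to the isobutyl group.
Enabling feature: on ring A the ether oxygen (C6) and the carboxyl carbon (C1) are neighbours and C1 also adjoins the C2 methoxy carbon, which is the pattern left when a nucleophile and then an electrophile add across a C1–C6 aryne polarised by a C2 methoxy group.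
Forward order: the side chain is built on ring A and the ring is turned into an ortho-silyl aryl triflate; the ring B phenoxide, the aryne and CO2 are joined in one operation; the enone is attached by a Heck reaction; a protecting-group exchange finishes the route.
Stereochemistry: the single (R) centre comes from asymmetric transfer hydrogenation of the aryl ketone with RuCl[(R,R)-TsDPEN](p-cymene); the E alkene comes from the Heck reaction.

Key step: step 12

Remark: the benzylic carbon is (R) (O > ring A carbon > CH2 > H); metal alkoxides, aryloxides and carboxylates that are only protonated on aqueous work-up are treated as salt forms of the product and carry no number of their own.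

**Route**

Step 1
Reactants: 1 4-hydroxy-2-methoxybenzaldehyde
Product: 2 4-formyl-3-methoxyphenyl N,N-diethylcarbamate
Conditions: Et2NCOCl, K2CO3, MeCN, reflux
Reagents that add atoms: N,N-diethylcarbamoyl chloride, CCN(CC)C(Cl)=O
Why: O-carbamoylation of the phenoxide (acyl substitution) masks the phenol and installs the directing group needed for the later ortho-lithiation.

Step 2
Reactants: 2 4-formyl-3-methoxyphenyl N,N-diethylcarbamate; 3 isobutylmagnesium bromide
Product: 4 4-(1-hydroxy-3-methylbutyl)-3-methoxyphenyl N,N-diethylcarbamate (racemate)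
Conditions: THF, −78 to 0 °C; then sat. aq. NH4Cl
Reagents that add atoms: none
Why: Grignard 1,2-addition to the aldehyde should proceed while the N,N-dialkyl carbamate stays inert at low temperature; the carbinol centre forms without control and is erased in step 3.

Step 3
Reactants: 4 4-(1-hydroxy-3-methylbutyl)-3-methoxyphenyl N,N-diethylcarbamate
Product: 5 3-methoxy-4-(3-methylbutanoyl)phenyl N,N-diethylcarbamate
Conditions: Dess–Martin periodinane, CH2Cl2, rt
Reagents that add atoms: none
Why: Dess–Martin oxidation of a secondary benzylic alcohol to the aryl ketone is mild and leaves the carbamate untouched.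

Step 4
Reactants: 5 3-methoxy-4-(3-methylbutanoyl)phenyl N,N-diethylcarbamate
Product: 6 4-[(1R)-1-hydroxy-3-methylbutyl]-3-methoxyphenyl N,N-diethylcarbamate
Conditions: RuCl[(R,R)-TsDPEN](p-cymene) (1 mol %), HCO2H/Et3N (5:2), 40 °C
Reagents that add atoms: none
Why: Noyori asymmetric transfer hydrogenation, in which the (R,R)-TsDPEN ruthenium hydride recognises the aryl flank through a CH–π contact and should deliver hydride to the Si face of the ketone, sets the (R) carbinol centre, the only stereocentre of the target.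

Step 5
Reactants: 6 4-[(1R)-1-hydroxy-3-methylbutyl]-3-methoxyphenyl N,N-diethylcarbamate
Product: 7 3-methoxy-4-[(1R)-3-methyl-1-(triisopropylsilyloxy)butyl]phenyl N,N-diethylcarbamate
Conditions: TIPSOTf, 2,6-lutidine, CH2Cl2, 0 °C to rt
Reagents that add atoms: triisopropylsilyl trifluoromethanesulfonate, CC(C)[Si](C(C)C)(C(C)C)OS(=O)(=O)C(F)(F)F
Why: O-silylation with a silyl triflate and a hindered base protects the crowded benzylic alcohol as a bulky ether that shields the benzylic C–H from base and resists the mild fluoride source of step 12; only the O–H bond reacts, so the configuration is retained.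

Step 6
Reactants: 7 3-methoxy-4-[(1R)-3-methyl-1-(triisopropylsilyloxy)butyl]phenyl N,N-diethylcarbamate
Product: 9 3-methoxy-4-[(1R)-3-methyl-1-(triisopropylsilyloxy)butyl]-2-(trimethylsilyl)phenyl N,N-diethylcarbamate, via aryllithium 8 (not isolated)
Conditions: s-BuLi, TMEDA, THF, −78 °C; then TMSCl, −78 °C to rt
Reagents that add atoms: chlorotrimethylsilane, C[Si](C)(C)Cl
Why: Directed ortho-metalation, in which the carbamate and methoxy groups cooperate to acidify the C–H between them, followed by silyl quench at −78 °C before an anionic Fries shift can occur, should place silicon on the future C1.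

Step 7
Reactants: 9 3-methoxy-4-[(1R)-3-methyl-1-(triisopropylsilyloxy)butyl]-2-(trimethylsilyl)phenyl N,N-diethylcarbamate
Product: 10 3-methoxy-4-[(1R)-3-methyl-1-(triisopropylsilyloxy)butyl]-2-(trimethylsilyl)phenol
Conditions: Cp2Zr(H)Cl, THF, rt; then H2O
Reagents that add atoms: none
Why: Reductive cleavage of the aryl O-carbamate by hydrozirconation of its carbonyl group with the Schwartz reagent releases the phenol under neutral conditions that spare the aryl–silicon bond and the silyl ether.

Step 8
Reactants: 10 3-methoxy-4-[(1R)-3-methyl-1-(triisopropylsilyloxy)butyl]-2-(trimethylsilyl)phenol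
Product: 11 3-methoxy-4-[(1R)-3-methyl-1-(triisopropylsilyloxy)butyl]-2-(trimethylsilyl)phenyl trifluoromethanesulfonate
Conditions: Tf2O, pyridine, CH2Cl2, 0 °C
Reagents that add atoms: trifluoromethanesulfonic anhydride, O=S(=O)(OS(=O)(=O)C(F)(F)F)C(F)(F)F
Why: O-sulfonylation of the phenol gives the ortho-silyl aryl triflate, the standard fluoride-triggered aryne precursor.

Step 9
Reactants: 12 2-hydroxy-4-methylbenzaldehyde
Product: 13 2-(methoxymethoxy)-4-methylbenzaldehyde
Conditions: MOMCl, iPr2NEt, CH2Cl2, 0 °C to rt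
Reagents that add atoms: chloromethyl methyl ether, COCCl
Why: O-alkylation of the phenol (Williamson-type acetal formation) fixes the protecting group on the oxygen that becomes the C2′ hydroxyl, so no later differentiation of a catechol is needed.

Step 10
Reactants: 13 2-(methoxymethoxy)-4-methylbenzaldehyde
Product: 15 2-(methoxymethoxy)-4-methylphenol, via aryl formate 14 (not isolated)
Conditions: mCPBA, CH2Cl2, 0 °C to rt; then K2CO3 (cat.), MeOH, rt
Reagents that add atoms: 3-chloroperbenzoic acid, OOC(=O)c1cccc(Cl)c1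
Why: Baeyer–Villiger (Dakin-type) oxidation of the electron-rich benzaldehyde proceeds by aryl migration to the formate, which is methanolysed to the phenol.

Step 11
Reactants: 15 2-(methoxymethoxy)-4-methylphenol
Product: 16 2-bromo-6-(methoxymethoxy)-4-methylphenol
Conditions: NBS, iPr2NH (cat.), CH2Cl2, 0 °C
Reagents that add atoms: N-bromosuccinimide, BrN1C(=O)CCC1=O
Why: Amine-mediated electrophilic aromatic bromination should go to the only free position ortho to the hydroxyl group, the para position being blocked by methyl, without generating acid that would harm the acetal.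

Step 12
Reactants: 11 3-methoxy-4-[(1R)-3-methyl-1-(triisopropylsilyloxy)butyl]-2-(trimethylsilyl)phenyl trifluoromethanesulfonate; 16 2-bromo-6-(methoxymethoxy)-4-methylphenol; 17 carbon dioxide
Product: 21 6-[2-bromo-6-(methoxymethoxy)-4-methylphenoxy]-2-methoxy-3-[(1R)-3-methyl-1-(triisopropylsilyloxy)butyl]benzoic acid, via potassium phenoxide 18 (not isolated), via aryne 19 (not isolated), via aryl anion 20 (not isolated)
Conditions: KH, THF, 0 °C (16 to its phenoxide); then 11, KF, 18-crown-6, CO2 (1 atm), THF, 0 °C to rt; then aq. HCl to pH 3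
Reagents that add atoms: none
Why: Proposed new method: fluoride attacks the trimethylsilyl group of 11 and triflate departs in a 1,2-elimination to give aryne 19; the inductively withdrawing C2 methoxy group distorts the triple bond so that phenoxide 18 adds at the distal carbon C6 and the charge develops at C1, flanked by the methoxy- and aryloxy-bearing carbons (20), and this stabilised aryl anion attacks CO2 to give the carboxylate. The closest known reaction types are the fluoride-promoted three-component couplings of arynes with amines and CO2 to anthranilic acids, the O-arylation of phenols with arynes, and the aryne annulation of salicylates in which the same kind of phenoxide-derived aryl anion is caught by a carbonyl group. No ring is closed and no stereocentre is formed; the remote (R) carbinol centre is not involved. The step needs site selectivity in the phenoxide addition, which the methoxy group next to the aryne secures (attack meta to it), and O- rather than C-arylation, which is secured because both ortho positions and the para position of 18 are substituted. It also needs carboxylation to outrun protonation, which is favoured by the preformed potassium phenoxide, the absence of protic species, THF as solvent and an excess of CO2.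

Step 13
Reactants: 21 6-[2-bromo-6-(methoxymethoxy)-4-methylphenoxy]-2-methoxy-3-[(1R)-3-methyl-1-(triisopropylsilyloxy)butyl]benzoic acid; 22 methyl vinyl ketone
Product: 23 2-methoxy-6-[2-(methoxymethoxy)-4-methyl-6-[(1E)-3-oxobut-1-en-1-yl]phenoxy]-3-[(1R)-3-methyl-1-(triisopropylsilyloxy)butyl]benzoic acid
Conditions: Pd(OAc)2 (5 mol %), P(t-Bu)3·HBF4 (10 mol %), Cy2NMe, 1,4-dioxane, 80 °C
Reagents that add atoms: none
Why: Mizoroki–Heck reaction, in which the bulky electron-rich phosphine lets zerovalent palladium insert into the hindered aryl bromide below the temperature at which the benzoate could decarboxylate, and syn insertion followed by syn β-hydride elimination should give the E-enone.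

Step 14
Reactants: 23 2-methoxy-6-[2-(methoxymethoxy)-4-methyl-6-[(1E)-3-oxobut-1-en-1-yl]phenoxy]-3-[(1R)-3-methyl-1-(triisopropylsilyloxy)butyl]benzoic acid
Product: 24 3-[(1R)-1-hydroxy-3-methylbutyl]-2-methoxy-6-[2-(methoxymethoxy)-4-methyl-6-[(1E)-3-oxobut-1-en-1-yl]phenoxy]benzoic acid
Conditions: TBAF, AcOH, THF, rt to 40 °C
Reagents that add atoms: none
Why: Fluoride-induced Si–O cleavage buffered with acetic acid frees the benzylic alcohol without acid, so the carbinol centre cannot ionise, and the enone and the acetal are left alone.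

Step 15
Reactants: 24 3-[(1R)-1-hydroxy-3-methylbutyl]-2-methoxy-6-[2-(methoxymethoxy)-4-methyl-6-[(1E)-3-oxobut-1-en-1-yl]phenoxy]benzoic acid
Product: 26 3-[(1R)-1-acetoxy-3-methylbutyl]-2-methoxy-6-[2-(methoxymethoxy)-4-methyl-6-[(1E)-3-oxobut-1-en-1-yl]phenoxy]benzoic acid, via mixed anhydride 25 (not isolated)
Conditions: Ac2O, pyridine, DMAP (cat.), CH2Cl2, rt; then H2O, rt
Reagents that add atoms: acetic anhydride, CC(=O)OC(C)=O
Why: DMAP-catalysed O-acetylation (nucleophilic catalysis) esterifies the secondary alcohol with retention, since only the O–H bond reacts; the carboxyl group is acetylated transiently to mixed anhydride 25, which water cleaves again, and the still protected phenol cannot compete.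

Step 16
Reactants: 26 3-[(1R)-1-acetoxy-3-methylbutyl]-2-methoxy-6-[2-(methoxymethoxy)-4-methyl-6-[(1E)-3-oxobut-1-en-1-yl]phenoxy]benzoic acid
Product: 27 3-[(1R)-1-acetoxy-3-methylbutyl]-6-[2-hydroxy-4-methyl-6-[(1E)-3-oxobut-1-en-1-yl]phenoxy]-2-methoxybenzoic acid (target)
Conditions: TFA, CH2Cl2, 0 °C; then H2O
Reagents that add atoms: none
Why: Acid-catalysed cleavage of the aryl methoxymethyl acetal through the methoxymethyl oxocarbenium ion should be fast because the phenol is a good leaving group, whereas the benzylic acetate, deactivated by the meta carboxyl group and a twisted methoxy group, should not ionise in a short exposure at 0 °C without water.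

**Compound list**

1 | 4-hydroxy-2-methoxybenzaldehyde | COc1cc(O)ccc1C=O | starting material
2 | 4-formyl-3-methoxyphenyl N,N-diethylcarbamate | CCN(CC)C(=O)Oc1ccc(C=O)c(OC)c1 | intermediate
3 | isobutylmagnesium bromide | CC(C)C[Mg]Br | starting material
4 | 4-(1-hydroxy-3-methylbutyl)-3-methoxyphenyl N,N-diethylcarbamate (racemate) | CCN(CC)C(=O)Oc1ccc(C(O)CC(C)C)c(OC)c1 | intermediate
5 | 3-methoxy-4-(3-methylbutanoyl)phenyl N,N-diethylcarbamate | CCN(CC)C(=O)Oc1ccc(C(=O)CC(C)C)c(OC)c1 | intermediate
6 | 4-[(1R)-1-hydroxy-3-methylbutyl]-3-methoxyphenyl N,N-diethylcarbamate | CCN(CC)C(=O)Oc1ccc([C@@H](CC(C)C)O)c(OC)c1 | intermediate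
7 | 3-methoxy-4-[(1R)-3-methyl-1-(triisopropylsilyloxy)butyl]phenyl N,N-diethylcarbamate | CCN(CC)C(=O)Oc1ccc([C@@H](CC(C)C)O[Si](C(C)C)(C(C)C)C(C)C)c(OC)c1 | intermediate
8 | {2-[(diethylcarbamoyl)oxy]-6-methoxy-5-[(1R)-3-methyl-1-(triisopropylsilyloxy)butyl]phenyl}lithium | CCN(CC)C(=O)Oc1ccc([C@@H](CC(C)C)O[Si](C(C)C)(C(C)C)C(C)C)c(OC)c1[Li] | intermediate (not isolated)
9 | 3-methoxy-4-[(1R)-3-methyl-1-(triisopropylsilyloxy)butyl]-2-(trimethylsilyl)phenyl N,N-diethylcarbamate | CCN(CC)C(=O)Oc1ccc([C@@H](CC(C)C)O[Si](C(C)C)(C(C)C)C(C)C)c(OC)c1[Si](C)(C)C | intermediate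
10 | 3-methoxy-4-[(1R)-3-methyl-1-(triisopropylsilyloxy)butyl]-2-(trimethylsilyl)phenol | COc1c([C@@H](CC(C)C)O[Si](C(C)C)(C(C)C)C(C)C)ccc(O)c1[Si](C)(C)C | intermediate
11 | 3-methoxy-4-[(1R)-3-methyl-1-(triisopropylsilyloxy)butyl]-2-(trimethylsilyl)phenyl trifluoromethanesulfonate | COc1c([C@@H](CC(C)C)O[Si](C(C)C)(C(C)C)C(C)C)ccc(OS(=O)(=O)C(F)(F)F)c1[Si](C)(C)C | intermediate
12 | 2-hydroxy-4-methylbenzaldehyde | Cc1ccc(C=O)c(O)c1 | starting material
13 | 2-(methoxymethoxy)-4-methylbenzaldehyde | COCOc1cc(C)ccc1C=O | intermediate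
14 | 2-(methoxymethoxy)-4-methylphenyl formate | COCOc1cc(C)ccc1OC=O | intermediate (not isolated)
15 | 2-(methoxymethoxy)-4-methylphenol | COCOc1cc(C)ccc1O | intermediate
16 | 2-bromo-6-(methoxymethoxy)-4-methylphenol | COCOc1cc(C)cc(Br)c1O | intermediate
17 | carbon dioxide | O=C=O | starting material
18 | potassium 2-bromo-6-(methoxymethoxy)-4-methylphenolate | COCOc1cc(C)cc(Br)c1[O-].[K+] | intermediate (not isolated)
19 | 3-methoxy-4-[(1R)-3-methyl-1-(triisopropylsilyloxy)butyl]benzyne (triple bond between C1 and C6 of ring A) | COC1=C([C@@H](CC(C)C)O[Si](C(C)C)(C(C)C)C(C)C)C=CC#C1 | intermediate (not isolated)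
20 | potassium 6-[2-bromo-6-(methoxymethoxy)-4-methylphenoxy]-2-methoxy-3-[(1R)-3-methyl-1-(triisopropylsilyloxy)butyl]benzen-1-ide (carbanion at C1) | COC1=C([C@@H](CC(C)C)O[Si](C(C)C)(C(C)C)C(C)C)C=CC(Oc2c(OCOC)cc(C)cc2Br)=[C-]1.[K+] | intermediate (not isolated)
21 | 6-[2-bromo-6-(methoxymethoxy)-4-methylphenoxy]-2-methoxy-3-[(1R)-3-methyl-1-(triisopropylsilyloxy)butyl]benzoic acid | COc1c([C@@H](CC(C)C)O[Si](C(C)C)(C(C)C)C(C)C)ccc(Oc2c(OCOC)cc(C)cc2Br)c1C(=O)O | intermediate
22 | methyl vinyl ketone (but-3-en-2-one) | CC(=O)C=C | starting material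
23 | 2-methoxy-6-[2-(methoxymethoxy)-4-methyl-6-[(1E)-3-oxobut-1-en-1-yl]phenoxy]-3-[(1R)-3-methyl-1-(triisopropylsilyloxy)butyl]benzoic acid | COc1c([C@@H](CC(C)C)O[Si](C(C)C)(C(C)C)C(C)C)ccc(Oc2c(OCOC)cc(C)cc2/C=C/C(C)=O)c1C(=O)O | intermediate
24 | 3-[(1R)-1-hydroxy-3-methylbutyl]-2-methoxy-6-[2-(methoxymethoxy)-4-methyl-6-[(1E)-3-oxobut-1-en-1-yl]phenoxy]benzoic acid | COc1c([C@@H](CC(C)C)O)ccc(Oc2c(OCOC)cc(C)cc2/C=C/C(C)=O)c1C(=O)O | intermediate
25 | acetic 3-[(1R)-1-acetoxy-3-methylbutyl]-2-methoxy-6-[2-(methoxymethoxy)-4-methyl-6-[(1E)-3-oxobut-1-en-1-yl]phenoxy]benzoic anhydride | COc1c([C@@H](CC(C)C)OC(C)=O)ccc(Oc2c(OCOC)cc(C)cc2/C=C/C(C)=O)c1C(=O)OC(C)=O | intermediate (not isolated)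
26 | 3-[(1R)-1-acetoxy-3-methylbutyl]-2-methoxy-6-[2-(methoxymethoxy)-4-methyl-6-[(1E)-3-oxobut-1-en-1-yl]phenoxy]benzoic acid | COc1c([C@@H](CC(C)C)OC(C)=O)ccc(Oc2c(OCOC)cc(C)cc2/C=C/C(C)=O)c1C(=O)O | intermediate
27 | 3-[(1R)-1-acetoxy-3-methylbutyl]-6-[2-hydroxy-4-methyl-6-[(1E)-3-oxobut-1-en-1-yl]phenoxy]-2-methoxybenzoic acid | COc1c([C@@H](CC(C)C)OC(C)=O)ccc(Oc2c(O)cc(C)cc2/C=C/C(C)=O)c1C(=O)O | target

**Step count and risks**

Total: 16 steps. Longest linear sequence: 13 steps (steps 1–8 and 12–16, from 1); the ring B branch (steps 9–11) has three steps.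

Step 12 (carboxylative three-component coupling). The C1 carbanion may be protonated before it meets CO2, the phenoxide may be held back as its carbonate adduct with CO2, or the phenoxide addition may lose its site preference. The fallback uses only known reaction types, sets out from 11 and comes back at 21. Fluoride-induced aryne formation in the presence of iodine (CsF, I2, MeCN, rt; insertion of the aryne into the I–I bond) should give 1,2-diiodo-3-methoxy-4-[(1R)-3-methyl-1-(triisopropylsilyloxy)butyl]benzene F1. Iodine–magnesium exchange at the iodine flanked by the methoxy group (iPrMgCl·LiCl, THF, −78 °C) and quenching with carbon dioxide 17 should give 6-iodo-2-methoxy-3-[(1R)-3-methyl-1-(triisopropylsilyloxy)butyl]benzoic acid F2. A carboxylate-assisted Ullmann ether coupling of this acid with phenol 16 (CuI, picolinic acid, K3PO4, DMSO, 80 °C), in which the iodide next to the carboxylate should react well before the bromide of ring B, then gives 21.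

Step 13 (Heck reaction). Insertion at the crowded, electron-rich bromide may be slow, methyl vinyl ketone may polymerise, the arylpalladium intermediate may cyclise onto ring A by C–H arylation, or the di-ortho-substituted benzoate may decarboxylate at the palladium centre. The fallback sets out from 21 and comes back at 23. Suzuki–Miyaura coupling with potassium vinyltrifluoroborate (PdCl2(dppf), Cs2CO3, THF/H2O, 70 °C) should give 6-[2-ethenyl-6-(methoxymethoxy)-4-methylphenoxy]-2-methoxy-3-[(1R)-3-methyl-1-(triisopropylsilyloxy)butyl]benzoic acid F3. Olefin cross-metathesis of this styrene with methyl vinyl ketone 22 (second-generation Hoveyda–Grubbs catalyst, CH2Cl2, 40 °C) should then give the E-enone 23.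

Step 16 (acetal cleavage beside the benzylic acetate). The benzylic acetate may ionise under the acid, with racemisation, elimination or ester exchange, and the methoxymethyl cation may alkylate the electron-rich ring. The fallback sets out from 23 and comes back at target 27, so that acid never meets the acetate. The acetal is removed while the benzylic oxygen is still a silyl ether (TFA, CH2Cl2, 0 °C), giving 6-[2-hydroxy-4-methyl-6-[(1E)-3-oxobut-1-en-1-yl]phenoxy]-2-methoxy-3-[(1R)-3-methyl-1-(triisopropylsilyloxy)butyl]benzoic acid F4. Desilylation (TBAF, AcOH, THF) gives 3-[(1R)-1-hydroxy-3-methylbutyl]-6-[2-hydroxy-4-methyl-6-[(1E)-3-oxobut-1-en-1-yl]phenoxy]-2-methoxybenzoic acid F5. Exhaustive acetylation (Ac2O, pyridine, DMAP) gives acetic 3-[(1R)-1-acetoxy-3-methylbutyl]-6-[2-acetoxy-4-methyl-6-[(1E)-3-oxobut-1-en-1-yl]phenoxy]-2-methoxybenzoic anhydride F6, which water converts into 3-[(1R)-1-acetoxy-3-methylbutyl]-6-[2-acetoxy-4-methyl-6-[(1E)-3-oxobut-1-en-1-yl]phenoxy]-2-methoxybenzoic acid F7. Selective methanolysis of the aryl acetate (K2CO3, MeOH, 0 °C), which is much more labile than the alkyl acetate, then gives 27.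

**Further compounds**

F1 | step 12 | 1,2-diiodo-3-methoxy-4-[(1R)-3-methyl-1-(triisopropylsilyloxy)butyl]benzene | COc1c([C@@H](CC(C)C)O[Si](C(C)C)(C(C)C)C(C)C)ccc(I)c1I
F2 | step 12 | 6-iodo-2-methoxy-3-[(1R)-3-methyl-1-(triisopropylsilyloxy)butyl]benzoic acid | COc1c([C@@H](CC(C)C)O[Si](C(C)C)(C(C)C)C(C)C)ccc(I)c1C(=O)O
F3 | step 13 | 6-[2-ethenyl-6-(methoxymethoxy)-4-methylphenoxy]-2-methoxy-3-[(1R)-3-methyl-1-(triisopropylsilyloxy)butyl]benzoic acid | COc1c([C@@H](CC(C)C)O[Si](C(C)C)(C(C)C)C(C)C)ccc(Oc2c(OCOC)cc(C)cc2C=C)c1C(=O)O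
F4 | step 16 | 6-[2-hydroxy-4-methyl-6-[(1E)-3-oxobut-1-en-1-yl]phenoxy]-2-methoxy-3-[(1R)-3-methyl-1-(triisopropylsilyloxy)butyl]benzoic acid | COc1c([C@@H](CC(C)C)O[Si](C(C)C)(C(C)C)C(C)C)ccc(Oc2c(O)cc(C)cc2/C=C/C(C)=O)c1C(=O)O
F5 | step 16 | 3-[(1R)-1-hydroxy-3-methylbutyl]-6-[2-hydroxy-4-methyl-6-[(1E)-3-oxobut-1-en-1-yl]phenoxy]-2-methoxybenzoic acid | COc1c([C@@H](CC(C)C)O)ccc(Oc2c(O)cc(C)cc2/C=C/C(C)=O)c1C(=O)O
F6 | step 16 | acetic 3-[(1R)-1-acetoxy-3-methylbutyl]-6-[2-acetoxy-4-methyl-6-[(1E)-3-oxobut-1-en-1-yl]phenoxy]-2-methoxybenzoic anhydride | COc1c([C@@H](CC(C)C)OC(C)=O)ccc(Oc2c(OC(C)=O)cc(C)cc2/C=C/C(C)=O)c1C(=O)OC(C)=O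
F7 | step 16 | 3-[(1R)-1-acetoxy-3-methylbutyl]-6-[2-acetoxy-4-methyl-6-[(1E)-3-oxobut-1-en-1-yl]phenoxy]-2-methoxybenzoic acid | COc1c([C@@H](CC(C)C)OC(C)=O)ccc(Oc2c(OC(C)=O)cc(C)cc2/C=C/C(C)=O)c1C(=O)O
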